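**Retrosynthetic overview** (side-chain carbons are numbered C1′–C21′ outward from the ring)
1. Target 12 ⇐ ethyl 3-henicosylpyrrole-2-carboxylate 10 (CO2Et → CH2OH → CHO).
2. Pyrrole (the only ring made, step 3) ⇐ silyl ynone 6 + glycine ethyl ester: N1–C5 by aza-Michael addition, then ring closure at the C2–C3 carbon–carbon bond.
3. Ynone 6 ⇐ 1-(silylethynyl)cyclododecanol 4 + 1-bromodecane 5: a ring-opening alkyl–alkyl coupling cuts C3–C11′ of a temporary cyclododecane and forms C11′–C12′.
4. 4 ⇐ cyclododecanone + ethynyltrimethylsilane.
5. Enabling feature: pyrrole C3 and the eleven CH2 groups C1′–C11′ form a 12-carbon unit that can be tied into a cyclododecane ring with oxygen on C3 and C4–C5 attached as an ethynyl group. An alkoxy radical on C3 then opens the ring exactly at C11′ and leaves the ynone needed for the annulation.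

Key step: step 2

Remark: the target has no stereocentre. The radicals of step 2 are treated as mechanism, not as numbered compounds.

**Route**

Step 1
Reactants: 1 cyclododecanone; 2 ethynyltrimethylsilane
Product: 4 1-[2-(trimethylsilyl)ethynyl]cyclododecan-1-ol, via lithium (trimethylsilyl)acetylide 3 (not isolated)
Conditions: 2, n-BuLi, THF, −78 °C; then 1, −78 °C → rt; H2O
Reagents that add atoms: none
Why: 1,2-addition of a lithium acetylide to a ketone; the silyl cap keeps the alkyne terminus inert in step 2, and no stereocentre is formed.

Step 2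
Reactants: 4 1-[2-(trimethylsilyl)ethynyl]cyclododecan-1-ol; 5 1-bromodecane
Product: 6 1-(trimethylsilyl)tetracos-1-yn-3-one
Conditions: 9-mesityl-3,6-di-tert-butyl-10-phenylacridinium BF4 (5 mol %), NiBr2·glyme (10 mol %), dtbbpy (12 mol %), 2,4,6-collidine (0.3 equiv), K2HPO4 (2 equiv), 5 (2 equiv), MeCN/PhCF3, 450 nm LEDs, rt
Reagents that add atoms: none
Why: Proposed new method: the excited acridinium and collidine should remove the O–H hydrogen of 4 by proton-coupled electron transfer, and the tertiary alkoxy radical should undergo β-scission of a ring C–C bond (the alkynyl group cannot leave as a radical, and the conjugated ynone carbonyl that forms drives the scission), which places a primary radical on the ring carbon that ends up eleven carbons from the new ketone. This radical should be captured by a (dtbbpy)Ni–decyl species formed from 5, and reductive elimination from Ni(III) should form the C(sp3)–C(sp3) bond, while the reduced photocatalyst returns nickel to its low-valent state, so the cycle is redox-neutral and only HBr is lost to the phosphate. The closest known reaction types are the photoredox/nickel ring-opening arylation of tertiary cycloalkanols and the nickel/photoredox coupling of alkyl radicals with primary alkyl bromides; merging them on a free propargylic cycloalkanol with an alkyl bromide is the new part. No ring is closed (the temporary 12-membered ring is opened) and no stereocentre is formed. The step needs scission to outrun transannular 1,5-hydrogen transfer and cross-coupling to outrun radical addition to the product and decyl homocoupling: the sp substituent speeds the scission, the silyl group shields the β-carbon of the ynone, and an excess of 5 keeps nickel loaded with decyl.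

Step 3
Reactants: 6 1-(trimethylsilyl)tetracos-1-yn-3-one; 7 glycine ethyl ester hydrochloride
Product: 10 ethyl 3-henicosyl-1H-pyrrole-2-carboxylate, via tetracos-1-yn-3-one 8 (not isolated), via glycinate enaminone 9 (not isolated)
Conditions: 7 (1.2 equiv), NaOEt (1.3 equiv), EtOH/THF, 0 °C → rt; then NaOEt (2 equiv), EtOH, reflux
Reagents that add atoms: none
Why: Ethoxide should cleave the C–Si bond of the silyl ynone, the amine of 7 should add to the terminal ynone (aza-Michael addition, N1–C5) to give the hydrogen-bonded Z-enaminone, and ethoxide should then close the ring at C2–C3 by an intramolecular aldol-type (Knoevenagel) condensation of the glycinate CH2 onto the ketone with loss of water, a known route from N-(3-oxoalkenyl)glycinates to pyrrole-2-carboxylates.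

Step 4
Reactants: 10 ethyl 3-henicosyl-1H-pyrrole-2-carboxylate
Product: 11 (3-henicosyl-1H-pyrrol-2-yl)methanol
Conditions: LiAlH4 (2.5 equiv), THF, 0 °C; H2O/aq. NaOH work-up; used crude
Reagents that add atoms: none
Why: Hydride reduction of the ester with LiAlH4 at 0 °C, where the N-metallated pyrrolylcarbinolate should persist without further reduction.

Step 5
Reactants: 11 (3-henicosyl-1H-pyrrol-2-yl)methanol
Product: 12 3-henicosyl-1H-pyrrole-2-carbaldehyde
Conditions: activated MnO2 (15 equiv), CH2Cl2, rt
Reagents that add atoms: none
Why: MnO2 oxidation of the benzylic-type pyrrol-2-ylmethanol should stop at the aldehyde (a vinylogous formamide) and leave the ring and the N–H untouched.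

**Compound list**
1 | cyclododecanone | O=C1CCCCCCCCCCC1 | starting material
2 | ethynyltrimethylsilane | C#C[Si](C)(C)C | starting material
3 | lithium (trimethylsilyl)acetylide | [Li]C#C[Si](C)(C)C | intermediate
4 | 1-[2-(trimethylsilyl)ethynyl]cyclododecan-1-ol | C[Si](C)(C)C#CC1(O)CCCCCCCCCCC1 | intermediate
5 | 1-bromodecane | CCCCCCCCCCBr | starting material
6 | 1-(trimethylsilyl)tetracos-1-yn-3-one | CCCCCCCCCCCCCCCCCCCCCC(=O)C#C[Si](C)(C)C | intermediate
7 | glycine ethyl ester hydrochloride | Cl.NCC(=O)OCC | starting material
8 | tetracos-1-yn-3-one | CCCCCCCCCCCCCCCCCCCCCC(=O)C#C | intermediate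
9 | ethyl N-[(1Z)-3-oxotetracos-1-en-1-yl]glycinate | CCCCCCCCCCCCCCCCCCCCCC(=O)/C=C\NCC(=O)OCC | intermediate
10 | ethyl 3-henicosyl-1H-pyrrole-2-carboxylate | CCCCCCCCCCCCCCCCCCCCCc1cc[nH]c1C(=O)OCC | intermediate
11 | (3-henicosyl-1H-pyrrol-2-yl)methanol | CCCCCCCCCCCCCCCCCCCCCc1cc[nH]c1CO | intermediate
12 | 3-henicosyl-1H-pyrrole-2-carbaldehyde | CCCCCCCCCCCCCCCCCCCCCc1cc[nH]c1C=O | target

**Step count and risks**
Total step count: 5. Longest linear sequence: 5 (1 → 4 → 6 → 10 → 11 → 12).

Steps most likely to fail:

1. Step 2 (proposed method). The alkoxy radical may form too slowly or be diverted by transannular hydrogen transfer. The ring-opened radical may be lost to reduction, dimerisation or addition to the ynone before nickel captures it, and decyl homocoupling or β-hydride elimination at nickel may dominate. Fallback, setting out from 1 and returning at 6, makes the same C11′–C12′ bond by known polar chemistry. Baeyer–Villiger oxidation of 1 (m-CPBA, CF3CO2H cat., CH2Cl2) should give oxacyclotridecan-2-one F1. Opening the lactone with 48 % HBr/H2SO4 at reflux should give 12-bromododecanoic acid F2. Decylmagnesium bromide F3 (from 5 and Mg, 2.3 equiv) with Li2CuCl4 (3 mol %) in THF at −20 °C should alkylate the bromide carbon of F2 to give docosanoic acid F4. SOCl2 should then give docosanoyl chloride F5, and Friedel–Crafts acylation of bis(trimethylsilyl)acetylene (AlCl3, CH2Cl2, 0 °C) should give 6.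

2. Step 3. The vinylogous-amide carbonyl of 9 is a weak electrophile and the glycinate CH2 a weak acid, so closure may be slow. It may be overtaken by attack of the enaminone carbon on the ester (3-hydroxypyrrole formation) or by hydrolytic loss of the glycine unit. Fallback, setting out from 6 and returning at 10, uses an N-sulfonylglycinate. Desilylation of 6 (K2CO3, EtOH) to 8 and aza-Michael addition of ethyl N-tosylglycinate (Cs2CO3 cat., MeCN) should give ethyl N-[(1E)-3-oxotetracos-1-en-1-yl]-N-tosylglycinate F6. DBU should close C2–C3 by aldol addition to ethyl 3-henicosyl-3-hydroxy-1-tosyl-2,3-dihydro-1H-pyrrole-2-carboxylate F7. Dehydration (POCl3, pyridine) should give ethyl 3-henicosyl-1-tosyl-1H-pyrrole-2-carboxylate F8, and NaOEt in EtOH should remove the sulfonyl group to give 10. The sulfonyl group acidifies the CH2, removes the enaminone deactivation of the ketone and blocks the N–H.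

3. Step 4. The aluminium alkoxide may be over-reduced through an azafulvene to the 2-methylpyrrole, and the pyrrolylcarbinol may self-condense under acid on work-up or storage. Fallback, setting out from 10 and ending at 12 without passing through 11: MeNH(OMe)·HCl/i-PrMgCl (THF, −20 °C) should convert the ester into 3-henicosyl-N-methoxy-N-methyl-1H-pyrrole-2-carboxamide F9. LiAlH4 (THF, −40 → 0 °C) should stop at the chelated tetrahedral intermediate and give 12 on hydrolysis.

**Further compounds**
F1 | step 2 | oxacyclotridecan-2-one | O=C1CCCCCCCCCCCO1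
F2 | step 2 | 12-bromododecanoic acid | OC(=O)CCCCCCCCCCCBr
F3 | step 2 | decylmagnesium bromide | CCCCCCCCCC[Mg]Br
F4 | step 2 | docosanoic acid | CCCCCCCCCCCCCCCCCCCCCC(=O)O
F5 | step 2 | docosanoyl chloride | CCCCCCCCCCCCCCCCCCCCCC(=O)Cl
F6 | step 3 | ethyl N-[(1E)-3-oxotetracos-1-en-1-yl]-N-tosylglycinate | CCCCCCCCCCCCCCCCCCCCCC(=O)/C=C/N(CC(=O)OCC)S(=O)(=O)c1ccc(C)cc1
F7 | step 3 | ethyl 3-henicosyl-3-hydroxy-1-tosyl-2,3-dihydro-1H-pyrrole-2-carboxylate | CCCCCCCCCCCCCCCCCCCCCC1(O)C=CN(S(=O)(=O)c2ccc(C)cc2)C1C(=O)OCC
F8 | step 3 | ethyl 3-henicosyl-1-tosyl-1H-pyrrole-2-carboxylate | CCCCCCCCCCCCCCCCCCCCCc1ccn(S(=O)(=O)c2ccc(C)cc2)c1C(=O)OCC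
F9 | step 4 | 3-henicosyl-N-methoxy-N-methyl-1H-pyrrole-2-carboxamide | CCCCCCCCCCCCCCCCCCCCCc1cc[nH]c1C(=O)N(C)OC
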